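Numbering used throughout: ring B atoms are C1 (carrying CO2Me) to C6, ring A atoms are C1' (carrying the ester carbonyl) to C6'. Compounds are numbered 1 to 21 in the order of the steps; 21 is the target.

## Analysis of the target

The target is a depside: two benzene rings joined by one aryl ester, with no further ring and no stereocentre. Ring A is a 3'-formyl-2',4'-dihydroxy-6'-methylbenzoyl unit. Ring B is a hexasubstituted benzene with CO2Me on C1, hydroxyl groups on C2 and C4, methyl groups on C3 and C6 and the ester oxygen on C5. The sensitive groups are the aryl aldehyde flanked by two phenols, the methyl ester and above all the aryl ester. The ester sits on C5 next to the free C4 hydroxyl, so base can move the acyl group between these two oxygens or cleave it. The difficulty is regiochemical: ring B carries three oxygens and only the one on C5 may be acylated, and the ring A acid is 2,6-disubstituted and therefore a poor acylating agent for a crowded phenol. The strategy rests on the fact that C1 and C6 of ring B with their CO2Me and methyl groups are the four carbons of a but-2-ynoate. C2 to C5, with the C3 methyl and one oxygen on each of C2, C4 and C5, are a 2-methylacetoacetate oxidised at its terminal carbon. The oxygen that becomes the C5 ester oxygen can thus be acylated while it is still on an open chain, and ring B is then closed around it.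

## Retrosynthetic reasoning

21 from 20. The two benzyl ether C–O bonds on ring A are cut last. Benzyl ethers can be removed under neutral conditions, which the base-sensitive C5 ester next to the C4 hydroxyl requires, and they are stable to every earlier step.

20 from 19. The formyl group is traced back to its dioxolane. The aldehyde must be masked while an aryllithium, a lithium amide and a silyl dienol ether are present, and it is freed by dilute acid before the hydrogenolysis so that no benzylic acetal is exposed to the catalyst.

19 from 16 and 17. Ring B is cut at C1–C2 and C5–C6. This releases the alkynoate 17 (C1, C6, CO2Me and the C6 methyl) and the electron-rich diene 16 (C2 to C5 with all three oxygens and the C3 methyl). The cut is made here because it gives the only pairing in which every ring B substituent is already in place on an acyclic partner and the ring A ester is already attached to the correct oxygen. The forward reaction has to deliver one regiochemistry of cycloaddition and then aromatise without losing the aroyloxy group.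

16 from 14 and 13. Diene 16 is the double silyl enol ether of the keto ester 13. No skeletal bond is made; the two enolisations fix the oxidation pattern and the polarity of the four-carbon unit. The forward steps have to enolise toward C2 and toward C4 of the chain without touching the ring A ester.

13 from 8 and 11. The ester is cut between the carboxylate oxygen and the chain CH2, not at the acyl C–O bond. The forward reaction is then an alkylation of a carboxylate by an α-halo ketone, which does not suffer from the two ortho substituents of acid 8.

11 from 9. The C–Br bond of 11 is cut back to the 2-methylacetoacetate 9. Bromination under acidic conditions is preferred to a base-mediated C-methylation of a γ-halo acetoacetate, because such enolates alkylate one another.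

8 from 6, 5 and 4. The C1'–carboxyl bond is cut back to the aryl bromide 6, the acetal to the aldehyde 5, and the C–Br bond to 4. In 4 the two open ring positions are equivalent, so bromination can give only one product, and halogen–metal exchange then puts the carboxyl group exactly where the bromine was.

4 from 2 and 1. The C3'–formyl bond is cut back to the bis-benzyl ether 2 of orcinol 1. The position between the two ether oxygens is the one that directed metalation reaches, so the formyl carbon enters first and without isomers.

## Alternatives that were turned down

Alternative 1: Ring A would be assembled last by a photochemical benzannulation. The diazo ketone A2, an ester of the ring B phenol A4, would undergo Wolff rearrangement to a ketene that adds the siloxyalkyne A3. Four-electron ring opening and six-electron ring closure on heating would then give the ring A phenol A1, with the formyl carbon present as a diethyl acetal. In its favour, the substitution pattern of ring A follows from the mechanism with no isomer problem, the union is convergent, and ring A arrives in one step where the chosen route needs five. On these points it is stronger. Against it, the hexasubstituted ring B is not addressed at all: A4 must be made separately with C5–OH free and C2 and C4 benzylated, which is the central regiochemical problem of the target. The aryl ester of A2 absorbs in the region used for the photolysis and can fragment. The alkene of A2 is doubly acceptor-substituted and can react with diazo groups. A1 needs three different deprotections. The chosen strategy instead builds the difficult ring in its key step and makes ring A by plain aromatic substitution.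

Alternative 2: Ring A would be formed on the finished ring B by a biomimetic aldol. The aryl trioxooctanoate A6, again an ester of A4, would cyclise under mild base from chain C2 onto the C7 ketone and dehydrate to the deformyl depside A5. In its favour, ring A is made in one step without protecting groups and without organometallic reagents, which is shorter than the chosen ring A sequence. Against it, the formyl carbon is missing and would have to be introduced late by electrophilic substitution, where C3' and C5' of A5 are both activated by two oxygens. The aryl oxide of A4 is a good leaving group, so attack of an enol oxygen on the ester carbonyl of A6 can expel it. A4 is still needed. The chosen strategy carries the formyl carbon from the second step and never has to choose between C3' and C5'.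

Alternative 3: Ring B would be closed by an intramolecular aldol of the open-chain triketo ester A8, which already bears the ring A aroyloxy group on chain C6. Attack of C2 on the C7 ketone and dehydration would give A7, which is the same compound as 20 of the chosen route. In its favour, it shares the main idea of the chosen route, namely closing ring B around an ester oxygen that is already acylated. Its ring closure is intramolecular and needs only base, which is easier than a bimolecular cycloaddition with a weakly activated alkyne, and it delivers the free aldehyde one step earlier. Against it, A8 has an acyloxy group on a carbon between two ketones; its enolate can pass the acyl group to a neighbouring enolate oxygen or undergo retro-Claisen cleavage. The free aldehyde of ring A is an acceptor for the 1,3-dicarbonyl enolates. The chain can also fold from C8 onto the C3 ketone, which gives a different benzene, and assembling A8 needs polyanion chemistry in the presence of a base-labile ester. The chosen strategy locks both enols as silyl ethers, works under neutral thermal conditions, and allows only one ring.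

Key step: step 10

Remark on the chemistry: the stereocentre at C2 of 11 and 13, the double bond geometry of 14 and the two sp3 centres of 18 are not controlled; all are lost before the target.

## Steps

Step 1
Reactants: 1 orcinol (5-methylbenzene-1,3-diol)
Product: 2 1,3-bis(benzyloxy)-5-methylbenzene
Conditions: BnBr (2.3 equiv), K2CO3, DMF, 60 °C
Reagents that add atoms: benzyl bromide, BrCc1ccccc1
Why: Williamson ether synthesis; both phenols are O-alkylated in a polar aprotic solvent, and the benzyl ethers withstand the organolithium, acid and silylation steps and can be removed at the end without base.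

Step 2
Reactants: 2 1,3-bis(benzyloxy)-5-methylbenzene
Product: 4 2,6-bis(benzyloxy)-4-methylbenzaldehyde, via aryllithium 3 (not isolated)
Conditions: n-BuLi, TMEDA, THF, 0 °C; then DMF, 0 °C to rt; aq NH4Cl
Reagents that add atoms: N,N-dimethylformamide, CN(C)C=O
Why: Directed ortho-metalation; the position between the two ether oxygens is the most acidic because both oxygens coordinate lithium, so aryllithium 3 should form there faster than the benzylic CH2 groups are attacked, and formylation puts the future aldehyde carbon on C3' without isomers.

Step 3
Reactants: 4 2,6-bis(benzyloxy)-4-methylbenzaldehyde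
Product: 5 2,6-bis(benzyloxy)-3-bromo-4-methylbenzaldehyde
Conditions: NBS (1.0 equiv), MeCN, 0 °C to rt, dark
Reagents that add atoms: N-bromosuccinimide, O=C1CCC(=O)N1Br
Why: Electrophilic aromatic bromination; the two open positions are equivalent by symmetry, each ortho to one ether oxygen, para to the other and meta to the formyl group, so only one monobromide can form and the first bromine slows a second substitution.

Step 4
Reactants: 5 2,6-bis(benzyloxy)-3-bromo-4-methylbenzaldehyde
Product: 6 2-[2,6-bis(benzyloxy)-3-bromo-4-methylphenyl]-1,3-dioxolane
Conditions: HOCH2CH2OH, p-TsOH (cat.), toluene, reflux, Dean–Stark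
Reagents that add atoms: ethane-1,2-diol, OCCO
Why: Acid-catalysed acetalisation with azeotropic removal of water; the aldehyde must be masked before the aryllithium, the lithium amide and the silyl dienol ether are generated, and aryl benzyl ethers and the bromide are inert to catalytic sulfonic acid.

Step 5
Reactants: 6 2-[2,6-bis(benzyloxy)-3-bromo-4-methylphenyl]-1,3-dioxolane
Product: 8 2,4-bis(benzyloxy)-3-(1,3-dioxolan-2-yl)-6-methylbenzoic acid, via aryllithium 7 (not isolated)
Conditions: n-BuLi, THF, −78 °C; then CO2 (dry gas), −78 to 0 °C; cold dilute HCl to pH 4
Reagents that add atoms: carbon dioxide, O=C=O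
Why: Bromine–lithium exchange and carboxylation; exchange at −78 °C is faster than any deprotonation, aryllithium 7 adds to carbon dioxide to place the carboxyl carbon on C1' between the methyl and a benzyloxy group, and acidification only to pH 4 in the cold should leave the dioxolane intact.

Step 6
Reactants: 9 methyl 2-methyl-3-oxobutanoate
Product: 11 methyl 4-bromo-2-methyl-3-oxobutanoate, via 2-bromo keto ester 10 (not isolated)
Conditions: Br2 (1.0 equiv), CHCl3, 0 °C to rt, 16 h
Reagents that add atoms: bromine, BrBr
Why: Bromination of a β-keto ester under acidic conditions; the kinetic tertiary bromide 10 is re-equilibrated by the hydrogen bromide formed to the primary γ-bromide 11, the known behaviour of 2-alkylacetoacetates, and no base is present that could cause self-alkylation.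

Step 7
Reactants: 8 2,4-bis(benzyloxy)-3-(1,3-dioxolan-2-yl)-6-methylbenzoic acid; 11 methyl 4-bromo-2-methyl-3-oxobutanoate
Product: 13 methyl 4-{[2,4-bis(benzyloxy)-3-(1,3-dioxolan-2-yl)-6-methylbenzoyl]oxy}-2-methyl-3-oxobutanoate, via cesium carboxylate 12 (not isolated)
Conditions: Cs2CO3 (0.5 equiv), DMF, rt; then 11, 0 °C to rt
Reagents that add atoms: none
Why: SN2 displacement of an α-halo ketone by a carboxylate; the hindered acid reacts through oxygen and not at its carbonyl carbon, the activated primary bromide reacts quickly, and the carboxylate is too weak a base to enolise the β-keto ester once all carbonate has been consumed.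

Step 8
Reactants: 13 methyl 4-{[2,4-bis(benzyloxy)-3-(1,3-dioxolan-2-yl)-6-methylbenzoyl]oxy}-2-methyl-3-oxobutanoate
Product: 14 methyl 4-{[2,4-bis(benzyloxy)-3-(1,3-dioxolan-2-yl)-6-methylbenzoyl]oxy}-2-methyl-3-(trimethylsilyloxy)but-2-enoate
Conditions: TMSCl, Et3N, toluene, rt
Reagents that add atoms: chlorotrimethylsilane, C[Si](C)(C)Cl
Why: O-silylation of the β-keto ester enol under amine base; if part of the material is silylated toward C4 instead, both monosilyl isomers should converge on the same diene in step 9.

Step 9
Reactants: 14 methyl 4-{[2,4-bis(benzyloxy)-3-(1,3-dioxolan-2-yl)-6-methylbenzoyl]oxy}-2-methyl-3-(trimethylsilyloxy)but-2-enoate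
Product: 16 (1Z,3Z)-4-methoxy-3-methyl-2,4-bis(trimethylsilyloxy)buta-1,3-dien-1-yl 2,4-bis(benzyloxy)-3-(1,3-dioxolan-2-yl)-6-methylbenzoate, via lithium dienolate 15 (not isolated)
Conditions: LiN(iPr)2 (LDA), THF, −78 °C; then TMSCl, −78 to 0 °C; pentane, filtration under argon
Reagents that add atoms: chlorotrimethylsilane, C[Si](C)(C)Cl
Why: Kinetic γ-deprotonation of a β-silyloxy enoate and O-silylation of the ester dienolate, the standard access to 1-alkoxy-1,3-bis(silyloxy)butadienes; the CH2 hydrogens are activated by the vinylogous ester and the acyloxy group, the hindered aryl ester resists the amide, and the acyloxy group is expected trans to the methyl-bearing carbon to avoid allylic strain (the ketene acetal geometry is of no consequence).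

Step 10
Reactants: 16 (1Z,3Z)-4-methoxy-3-methyl-2,4-bis(trimethylsilyloxy)buta-1,3-dien-1-yl 2,4-bis(benzyloxy)-3-(1,3-dioxolan-2-yl)-6-methylbenzoate; 17 methyl but-2-ynoate
Product: 19 methyl 5-{[2,4-bis(benzyloxy)-3-(1,3-dioxolan-2-yl)-6-methylbenzoyl]oxy}-2,4-dihydroxy-3,6-dimethylbenzoate, via cyclohexa-1,4-diene cycloadduct 18 (not isolated)
Conditions: 17 (5 equiv), toluene, 120 °C, sealed tube; then 10% aq citric acid, THF, 0 °C
Reagents that add atoms: none
Why: This is the Diels–Alder reaction of a 1-alkoxy-1,3-bis(silyloxy)butadiene with an alkynoate followed by aromatisation, a known route to salicylates, applied here to a 2-methyl-4-acyloxy diene. The electron-rich diene 16 and the electron-poor alkyne 17 should combine in an intermolecular, normal-electron-demand [4+2] cycloaddition that forms the ring B bonds C5–C6 and C1–C2 and closes ring B as the cyclohexa-1,4-diene 18, the bond to the alkyne β-carbon being the more advanced one in an asynchronous transition state. The step needs regioselectivity only: the largest HOMO coefficient of 16 lies on the CH(O-aroyl) terminus, because the two oxygens on the ketene acetal carbon and the silyloxy group two carbons away all push electron density there while the acyloxy group is only a weak donor, and the largest LUMO coefficient of 17 lies on its methyl-bearing β-carbon, so the ester oxygen ends next to the C6 methyl and the ketal carbon next to the carbon bearing CO2Me. The two sp3 centres of 18 form without control and both disappear, so no stereocentre has to be set. In dilute aqueous acid the mixed methyl silyl ketal collapses with loss of methanol to a cross-conjugated dienone, the hydrogen on the carbon bearing the aroyloxy group moves to oxygen to give the C2 phenol, and the silyl ether at C4 is hydrolysed. Loss of the aroyloxy group is not open, since the ketal carbon para to it has no hydrogen for a 1,4-elimination and ionisation at C5 would give a cation that no oxygen can stabilise. The methyl group on the diene favours the s-cis conformation, and the aroyloxy group on the outside of the diene terminus should slow the reaction but not redirect it.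

Step 11
Reactants: 19 methyl 5-{[2,4-bis(benzyloxy)-3-(1,3-dioxolan-2-yl)-6-methylbenzoyl]oxy}-2,4-dihydroxy-3,6-dimethylbenzoate
Product: 20 methyl 5-{[2,4-bis(benzyloxy)-3-formyl-6-methylbenzoyl]oxy}-2,4-dihydroxy-3,6-dimethylbenzoate
Conditions: 1 M HCl, THF, rt
Reagents that add atoms: water, O
Why: Acid-catalysed acetal hydrolysis; the electron-rich aryl dioxolane ionises readily, while the aryl ester, the methyl ester and the benzyl ethers are stable to dilute aqueous acid at room temperature, and acidic conditions avoid acyl migration between the C5 and C4 oxygens.

Step 12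
Reactants: 20 methyl 5-{[2,4-bis(benzyloxy)-3-formyl-6-methylbenzoyl]oxy}-2,4-dihydroxy-3,6-dimethylbenzoate
Product: 21 methyl 5-[(3-formyl-2,4-dihydroxy-6-methylbenzoyl)oxy]-2,4-dihydroxy-3,6-dimethylbenzoate
Conditions: H2 (1 atm), 10% Pd/C, EtOAc, rt, stopped at full conversion
Reagents that add atoms: none
Why: Catalytic hydrogenolysis of aryl benzyl ethers; these cleave fast under neutral conditions, the formyl group is flanked by two ortho substituents and becomes doubly hydrogen-bonded as the phenols are released, which slows its reduction, and no base is present that could move the acyl group.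

## Compound list

1 | orcinol (5-methylbenzene-1,3-diol) | Cc1cc(O)cc(O)c1 | starting material
2 | 1,3-bis(benzyloxy)-5-methylbenzene | Cc1cc(OCc2ccccc2)cc(OCc2ccccc2)c1 | intermediate
3 | [2,6-bis(benzyloxy)-4-methylphenyl]lithium | [Li]c1c(OCc2ccccc2)cc(C)cc1OCc1ccccc1 | intermediate (not isolated)
4 | 2,6-bis(benzyloxy)-4-methylbenzaldehyde | O=Cc1c(OCc2ccccc2)cc(C)cc1OCc1ccccc1 | intermediate
5 | 2,6-bis(benzyloxy)-3-bromo-4-methylbenzaldehyde | O=Cc1c(OCc2ccccc2)cc(C)c(Br)c1OCc1ccccc1 | intermediate
6 | 2-[2,6-bis(benzyloxy)-3-bromo-4-methylphenyl]-1,3-dioxolane | Cc1cc(OCc2ccccc2)c(C2OCCO2)c(OCc2ccccc2)c1Br | intermediate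
7 | [2,4-bis(benzyloxy)-3-(1,3-dioxolan-2-yl)-6-methylphenyl]lithium | [Li]c1c(C)cc(OCc2ccccc2)c(C2OCCO2)c1OCc1ccccc1 | intermediate (not isolated)
8 | 2,4-bis(benzyloxy)-3-(1,3-dioxolan-2-yl)-6-methylbenzoic acid | OC(=O)c1c(C)cc(OCc2ccccc2)c(C2OCCO2)c1OCc1ccccc1 | intermediate
9 | methyl 2-methyl-3-oxobutanoate | COC(=O)C(C)C(C)=O | starting material
10 | methyl 2-bromo-2-methyl-3-oxobutanoate | COC(=O)C(C)(Br)C(C)=O | intermediate (not isolated)
11 | methyl 4-bromo-2-methyl-3-oxobutanoate (racemic) | COC(=O)C(C)C(=O)CBr | intermediate
12 | cesium 2,4-bis(benzyloxy)-3-(1,3-dioxolan-2-yl)-6-methylbenzoate | [Cs+].[O-]C(=O)c1c(C)cc(OCc2ccccc2)c(C2OCCO2)c1OCc1ccccc1 | intermediate (not isolated)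
13 | methyl 4-{[2,4-bis(benzyloxy)-3-(1,3-dioxolan-2-yl)-6-methylbenzoyl]oxy}-2-methyl-3-oxobutanoate (racemic) | COC(=O)C(C)C(=O)COC(=O)c1c(C)cc(OCc2ccccc2)c(C2OCCO2)c1OCc1ccccc1 | intermediate
14 | methyl 4-{[2,4-bis(benzyloxy)-3-(1,3-dioxolan-2-yl)-6-methylbenzoyl]oxy}-2-methyl-3-(trimethylsilyloxy)but-2-enoate (double bond isomers) | COC(=O)C(C)=C(O[Si](C)(C)C)COC(=O)c1c(C)cc(OCc2ccccc2)c(C2OCCO2)c1OCc1ccccc1 | intermediate
15 | lithium dienolate of 14 (lithium on the ester oxygen) | [Li]OC(OC)=C(C)C(O[Si](C)(C)C)=COC(=O)c1c(C)cc(OCc2ccccc2)c(C2OCCO2)c1OCc1ccccc1 | intermediate (not isolated)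
16 | (1Z,3Z)-4-methoxy-3-methyl-2,4-bis(trimethylsilyloxy)buta-1,3-dien-1-yl 2,4-bis(benzyloxy)-3-(1,3-dioxolan-2-yl)-6-methylbenzoate | CO/C(O[Si](C)(C)C)=C(C)/C(O[Si](C)(C)C)=C/OC(=O)c1c(C)cc(OCc2ccccc2)c(C2OCCO2)c1OCc1ccccc1 | intermediate
17 | methyl but-2-ynoate | CC#CC(=O)OC | starting material
18 | methyl 3-{[2,4-bis(benzyloxy)-3-(1,3-dioxolan-2-yl)-6-methylbenzoyl]oxy}-6-methoxy-2,5-dimethyl-4,6-bis(trimethylsilyloxy)cyclohexa-1,4-diene-1-carboxylate (diastereomer mixture) | COC(=O)C1=C(C)C(OC(=O)c2c(C)cc(OCc3ccccc3)c(C3OCCO3)c2OCc2ccccc2)C(O[Si](C)(C)C)=C(C)C1(OC)O[Si](C)(C)C | intermediate (not isolated)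
19 | methyl 5-{[2,4-bis(benzyloxy)-3-(1,3-dioxolan-2-yl)-6-methylbenzoyl]oxy}-2,4-dihydroxy-3,6-dimethylbenzoate | COC(=O)c1c(C)c(OC(=O)c2c(C)cc(OCc3ccccc3)c(C3OCCO3)c2OCc2ccccc2)c(O)c(C)c1O | intermediate
20 | methyl 5-{[2,4-bis(benzyloxy)-3-formyl-6-methylbenzoyl]oxy}-2,4-dihydroxy-3,6-dimethylbenzoate | COC(=O)c1c(C)c(OC(=O)c2c(C)cc(OCc3ccccc3)c(C=O)c2OCc2ccccc2)c(O)c(C)c1O | intermediate
21 | methyl 5-[(3-formyl-2,4-dihydroxy-6-methylbenzoyl)oxy]-2,4-dihydroxy-3,6-dimethylbenzoate | COC(=O)c1c(C)c(OC(=O)c2c(C)cc(O)c(C=O)c2O)c(O)c(C)c1O | target

## Step count and least certain steps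

Total step count: 12. Longest linear sequence: 11 steps (steps 1 to 5 and 7 to 12, from 1); step 6 is a one-step branch that joins at step 7.

Step 10 (key step). The cycloaddition may be too slow to compete with thermal desilylation or decomposition of the diene, because both bond-forming termini are substituted and the alkyne is activated by one ester only. The first C–C bond may also form without ring closure, through silyl transfer after a Michael-type addition. The fallback sets out from 16 and returns at 19. Diene 16 would be heated at 60 to 80 °C in toluene with commercially available methyl buta-2,3-dienoate (C=C=CC(=O)OC) in place of 17. The allenic ester reacts at its α,β-double bond, which is less hindered and more reactive than the alkyne, with the same polarity, and should give the exocyclic methylene cycloadduct F1 (not isolated). The same acidic work-up removes methanol and the silyl groups and moves the exocyclic double bond into the ring, which gives 19.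

Step 9. The lithium amide may deprotonate the ring A methyl group ortho to the ester, or the lithium dienolate may transfer the aroyl group from oxygen to carbon before it is silylated. The fallback sets out from 13 (step 8 is then not needed) and returns at 19. Keto ester 13 would be enolised without a strong base by TBSOTf (2.5 equiv) and Et3N in CH2Cl2 at 0 °C, the amine being kept in excess to protect the dioxolane, to give the bis(tert-butyldimethylsilyl) diene F2, which is robust enough to be purified. F2 and 17 would be heated as in step 10 to the bis-silyl cycloadduct F3 (not isolated), and HF·pyridine in THF would collapse the ketal and free the C4 phenol to give 19.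

Step 2. Deprotonation at a benzylic CH2 of the ether groups, followed by anionic rearrangement, may compete with ring metalation. The fallback sets out from 1 and returns at 4. Orcinol 1 would be converted with MOMCl and iPr2NEt into 1,3-bis(methoxymethoxy)-5-methylbenzene F4, whose acetal ethers direct lithiation strongly and have no benzylic hydrogens. Lithiation with n-BuLi and TMEDA and formylation with DMF would give 2,6-bis(methoxymethoxy)-4-methylbenzaldehyde F5. HCl in methanol would release 2,6-dihydroxy-4-methylbenzaldehyde F6, and benzylation with BnBr and K2CO3 in DMF would give 4.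

Step 12. Over-reduction of the formyl group to a hydroxymethyl or methyl group may occur, or the crowded C2' benzyl ether may cleave slowly so that the reaction has to run long. The fallback sets out from 20 and returns at 21. The benzyl ethers would be cleaved without hydrogen by BCl3 with pentamethylbenzene as cation scavenger in CH2Cl2 at −78 °C, conditions that leave aldehydes and esters untouched at this temperature; no new compound arises on this way (F0).

## Further compounds

F1 | step 10 | methyl 5-{[2,4-bis(benzyloxy)-3-(1,3-dioxolan-2-yl)-6-methylbenzoyl]oxy}-2-methoxy-3-methyl-6-methylidene-2,4-bis(trimethylsilyloxy)cyclohex-3-ene-1-carboxylate (diastereomer mixture) | COC(=O)C1C(=C)C(OC(=O)c2c(C)cc(OCc3ccccc3)c(C3OCCO3)c2OCc2ccccc2)C(O[Si](C)(C)C)=C(C)C1(OC)O[Si](C)(C)C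
F2 | step 9 | (1Z,3Z)-2,4-bis(tert-butyldimethylsilyloxy)-4-methoxy-3-methylbuta-1,3-dien-1-yl 2,4-bis(benzyloxy)-3-(1,3-dioxolan-2-yl)-6-methylbenzoate | CO/C(O[Si](C)(C)C(C)(C)C)=C(C)/C(O[Si](C)(C)C(C)(C)C)=C/OC(=O)c1c(C)cc(OCc2ccccc2)c(C2OCCO2)c1OCc1ccccc1
F3 | step 9 | methyl 3-{[2,4-bis(benzyloxy)-3-(1,3-dioxolan-2-yl)-6-methylbenzoyl]oxy}-4,6-bis(tert-butyldimethylsilyloxy)-6-methoxy-2,5-dimethylcyclohexa-1,4-diene-1-carboxylate (diastereomer mixture) | COC(=O)C1=C(C)C(OC(=O)c2c(C)cc(OCc3ccccc3)c(C3OCCO3)c2OCc2ccccc2)C(O[Si](C)(C)C(C)(C)C)=C(C)C1(OC)O[Si](C)(C)C(C)(C)C
F4 | step 2 | 1,3-bis(methoxymethoxy)-5-methylbenzene | COCOc1cc(C)cc(OCOC)c1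
F5 | step 2 | 2,6-bis(methoxymethoxy)-4-methylbenzaldehyde | COCOc1cc(C)cc(OCOC)c1C=O
F6 | step 2 | 2,6-dihydroxy-4-methylbenzaldehyde | Cc1cc(O)c(C=O)c(O)c1
F0 | step 12 | none | none
A1 | alternative 1 | methyl 2,4-bis(benzyloxy)-5-{[3-(diethoxymethyl)-2-hydroxy-6-methyl-4-(triisopropylsilyloxy)benzoyl]oxy}-3,6-dimethylbenzoate | COC(=O)c1c(C)c(OC(=O)c2c(C)cc(O[Si](C(C)C)(C(C)C)C(C)C)c(C(OCC)OCC)c2O)c(OCc2ccccc2)c(C)c1OCc1ccccc1
A2 | alternative 1 | 2,4-bis(benzyloxy)-5-(methoxycarbonyl)-3,6-dimethylphenyl (2E)-5-diazo-3-methyl-4-oxopent-2-enoate | COC(=O)c1c(C)c(OC(=O)/C=C(\C)C(=O)C=[N+]=[N-])c(OCc2ccccc2)c(C)c1OCc1ccccc1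
A3 | alternative 1 | 3,3-diethoxy-1-(triisopropylsilyloxy)prop-1-yne | CCOC(OCC)C#CO[Si](C(C)C)(C(C)C)C(C)C
A4 | alternative 1 | methyl 2,4-bis(benzyloxy)-5-hydroxy-3,6-dimethylbenzoate | COC(=O)c1c(C)c(O)c(OCc2ccccc2)c(C)c1OCc1ccccc1
A5 | alternative 2 | methyl 2,4-bis(benzyloxy)-5-[(2,4-dihydroxy-6-methylbenzoyl)oxy]-3,6-dimethylbenzoate | COC(=O)c1c(C)c(OC(=O)c2c(C)cc(O)cc2O)c(OCc2ccccc2)c(C)c1OCc1ccccc1
A6 | alternative 2 | 2,4-bis(benzyloxy)-5-(methoxycarbonyl)-3,6-dimethylphenyl 3,5,7-trioxooctanoate | COC(=O)c1c(C)c(OC(=O)CC(=O)CC(=O)CC(C)=O)c(OCc2ccccc2)c(C)c1OCc1ccccc1
A7 | alternative 3 | methyl 5-{[2,4-bis(benzyloxy)-3-formyl-6-methylbenzoyl]oxy}-2,4-dihydroxy-3,6-dimethylbenzoate (identical with 20) | COC(=O)c1c(C)c(OC(=O)c2c(C)cc(OCc3ccccc3)c(C=O)c2OCc2ccccc2)c(O)c(C)c1O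
A8 | alternative 3 | methyl 6-{[2,4-bis(benzyloxy)-3-formyl-6-methylbenzoyl]oxy}-4-methyl-3,5,7-trioxooctanoate (stereoisomer mixture) | COC(=O)CC(=O)C(C)C(=O)C(OC(=O)c1c(C)cc(OCc2ccccc2)c(C=O)c1OCc1ccccc1)C(C)=O
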